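C1 = lactone C=O, C2–C6 = ring CH2, C7 = ring CH–O, C8/C9/C10 = cyclopropane (C9 = CH2), C11=C12 (E), C13/C14 = diol, C16=C17 (Z), C22 = CH3.
Cuts: C11=C12 (Julia–Kocienski) gives a C1–C11 lactone sulfone and a C12–C22 aldehyde. In the oxocanone a transannular C1–C5 bond is put back (reverse of an alkoxy-radical β-scission). Then follow C1–C2 (key closure), C4–C5 (enolate alkylation), C8–C9/C9–C10 (cyclopropanation) and C8=C10 (Wittig); in the side chain, C15–C16 (acetylide alkylation).
Enabling feature: in the ring O–C1–C2–C3–C4–C5–C6–C7, C1 and C5 face each other. One extra C1–C5 bond divides the ring into a γ-butyrolactone (O, C1, C5, C6, C7) and a cyclopentane (C1–C5). The medium-ring closure thus becomes a 5-exo attack of C2 on the carbonyl C1 of a butyrolactone, and scission of the shared bond then merges the two small rings.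
Ring order forward: butyrolactone (in the starting material), cyclopropane, cyclopentanone by C1–C2 closure (the C1–O bond opens in this acyl substitution and returns in the lactol tautomer), oxocan-2-one by C1–C5 scission (helpers: the C1–C5 bond and a C5 iodide, both removed), chain joined at C11=C12, diol released.
Stereochemistry: C7 comes from the D-glutamic acid-derived lactone alcohol 1, whose five carbons become C1, C5, C6, C7 and C8. C8/C10 come from the (S,S)-dioxaborolane of the Charette cyclopropanation, and C13/C14 from L-tartaric acid as L-threitol acetonide 17. The E-alkenes come from the Wittig and Julia–Kocienski steps, the Z-alkene from Lindlar hydrogenation.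

Key step: step 6

Remark on the chemistry: C5 in 9–12 and C1 in 11 are temporary stereocentres. They should arise as mixtures, are written without descriptor, and are erased in steps 7 and 8.

Step 1
Reactants: 1 (R)-5-(hydroxymethyl)dihydrofuran-2(3H)-one; 2 (triphenylphosphoranylidene)acetaldehyde
Product: 4 (E)-3-[(2R)-5-oxotetrahydrofuran-2-yl]prop-2-enal, via lactone aldehyde 3 (not isolated)
Conditions: (COCl)2, DMSO, CH2Cl2, −78 °C; Et3N, −78 → 0 °C; then 2, 0 °C → rt
Reagents that add atoms: none
Why: One-pot Swern oxidation and Wittig olefination spare the isolation of the water-soluble and epimerisable α-acyloxy aldehyde 3, the stabilised ylide should give the E-enal (C8=C10), and C7 is carried over unchanged from 1.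

Step 2
Reactants: 4 (E)-3-[(2R)-5-oxotetrahydrofuran-2-yl]prop-2-enal
Product: 5 (5R)-5-[(E)-3-hydroxyprop-1-enyl]dihydrofuran-2(3H)-one
Conditions: NaBH4, CeCl3·7H2O, MeOH, −40 °C
Reagents that add atoms: none
Why: Luche reduction: the cerium-modified borohydride should reduce the enal carbonyl in the 1,2-sense far faster than it touches the lactone, and no stereocentre is formed.

Step 3
Reactants: 5 (5R)-5-[(E)-3-hydroxyprop-1-enyl]dihydrofuran-2(3H)-one
Product: 6 (5R)-5-[(1R,2R)-2-(hydroxymethyl)cyclopropyl]dihydrofuran-2(3H)-one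
Conditions: Et2Zn, CH2I2, DME, CH2Cl2, −10 °C; (4S,5S)-2-butyl-N,N,N',N'-tetramethyl-1,3,2-dioxaborolane-4,5-dicarboxamide (1.2 equiv), −10 °C → rt; aq NH4Cl
Reagents that add atoms: diiodomethane, ICI
Why: Charette asymmetric Simmons–Smith cyclopropanation: the zinc alkoxide of 5 binds to the (S,S)-dioxaborolane, which directs the zinc carbenoid to one alkene face (reagent control, in the sense known for E-allylic alcohols), and the stereospecific syn addition turns the E-alkene into the trans-cyclopropane with C8 = R and C10 = R (C10 is renamed S once C11 becomes an alkene carbon).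

Step 4
Reactants: 6 (5R)-5-[(1R,2R)-2-(hydroxymethyl)cyclopropyl]dihydrofuran-2(3H)-one
Product: 7 (5R)-5-[(1R,2R)-2-{[(tert-butyldiphenylsilyl)oxy]methyl}cyclopropyl]dihydrofuran-2(3H)-one
Conditions: TBDPSCl, imidazole, CH2Cl2, 0 °C → rt
Reagents that add atoms: tert-butyl(chloro)diphenylsilane, CC(C)(C)[Si](Cl)(c1ccccc1)c1ccccc1
Why: Imidazole-promoted silylation of a primary alcohol gives an ether that should survive enolate, SmI2, hypoiodite and tin hydride conditions.

Step 5
Reactants: 7 TBDPS-protected cyclopropyl butyrolactone; 8 1,3-diiodopropane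
Product: 9 (5R)-5-[(1R,2R)-2-{[(tert-butyldiphenylsilyl)oxy]methyl}cyclopropyl]-3-(3-iodopropyl)dihydrofuran-2(3H)-one
Conditions: LDA, THF, −78 °C; 8 (4 equiv), DMPU, −78 → −20 °C
Reagents that add atoms: none
Why: Alkylation of the lithium lactone enolate (SN2) with an excess of the diiodide, so that only one C–I bond reacts, attaches C4 to C5; attack anti to the C7 substituent should favour the 3,5-trans isomer, but the C5 configuration is of no consequence.

Step 6
Reactants: 9 α-(3-iodopropyl) butyrolactone
Product: 10 2-[(2R)-2-hydroxy-2-{(1R,2R)-2-[(tert-butyldiphenylsilyloxy)methyl]cyclopropyl}ethyl]cyclopentan-1-one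
Conditions: SmI2 (2.2 equiv), Fe(dbm)3 (cat.), THF, −30 °C → rt; pH 7 buffer
Reagents that add atoms: none
Why: SmI2 reduces the primary C2–I bond by two single-electron transfers to an alkylsamarium(III), which adds to the lactone carbonyl C1 and forms the C1–C2 bond; the tetrahedral samarium alkoxide collapses with expulsion of the C7 alkoxide (addition–elimination), and the quench protonates that oxygen to give hydroxy ketone 10. The closest known reaction type is the samarium Barbier reaction in its intramolecular nucleophilic acyl substitution form, shown for iodoalkyl esters and lactones under iron(III) catalysis. The cyclopentane ring (C1–C5) closes in the 5-exo-trig mode, the carbonyl oxygen staying outside the new ring, which is far easier than any direct closure of the eight-membered ring. No new stereocentre remains in 10, since C1 is trigonal and C5 is temporary and epimerisable, while C7, C8 and C10 take no part. The step needs chemoselective reduction of C–I: without HMPA or a proton source SmI2 leaves the unactivated lactone, the silyl ether and the cyclopropane (not adjacent to any radical or ketyl centre) untouched and reduces a dialkyl ketone only slowly, each molecule carries a single C–I bond so that no organosamarium is left to add to the new ketone, and only 2.2 equiv of reductant are used. After this step all eight atoms of the later ring are joined in the right order, the C7 oxygen can return to C1 as a lactol, and only the C1–C5 bond then has to be cut.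

Step 7
Reactants: 10 γ-hydroxy ketone
Product: 12 (8R)-6-iodo-8-[(1R,2R)-2-{[(tert-butyldiphenylsilyl)oxy]methyl}cyclopropyl]oxocan-2-one, via bicyclic lactol 11 (not isolated)
Conditions: PhI(OAc)2, I2, cyclohexane/CH2Cl2, tungsten lamp, rt
Reagents that add atoms: iodine, II
Why: Suárez hypoiodite fragmentation: 10 closes reversibly to the lactol 11 (ring-chain tautomerism, cis fusion forced by the bicyclo[3.3.0] frame), the O–I bond of its hypoiodite is homolysed by light, and the C1 alkoxy radical undergoes β-scission of the ring-fusion bond C1–C5, favoured because it forms the ester C=O and a secondary rather than a primary radical, after which iodine traps C5 and the two five-membered rings have merged into the oxocan-2-one with C7 untouched.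

Step 8
Reactants: 12 6-iodo-oxocan-2-one
Product: 13 (8R)-8-[(1R,2R)-2-{[(tert-butyldiphenylsilyl)oxy]methyl}cyclopropyl]oxocan-2-one
Conditions: Bu3SnH, AIBN (cat.), PhH, 80 °C
Reagents that add atoms: none
Why: Radical chain dehalogenation with tin hydride removes the helper iodide; the C5 radical is separated from the cyclopropane by C6 and C7, so no cyclopropylcarbinyl opening is expected.

Step 9
Reactants: 13 TBDPS-protected cyclopropyl oxocanone
Product: 14 (8R)-8-[(1R,2R)-2-(hydroxymethyl)cyclopropyl]oxocan-2-one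
Conditions: HF·pyridine, pyridine, THF, 0 °C → rt
Reagents that add atoms: none
Why: Fluoride-induced Si–O cleavage under buffered, non-basic conditions frees the C11 alcohol without opening or transesterifying the medium-ring lactone.

Step 10
Reactants: 14 (8R)-8-[(1R,2R)-2-(hydroxymethyl)cyclopropyl]oxocan-2-one
Product: 15 (8R)-8-[(1R,2R)-2-{[(1-phenyl-1H-tetrazol-5-yl)sulfanyl]methyl}cyclopropyl]oxocan-2-one
Conditions: 1-phenyl-1H-tetrazole-5-thiol, PPh3, DIAD, THF, 0 °C → rt
Reagents that add atoms: 1-phenyl-1H-tetrazole-5-thiol, Sc1nnnn1-c1ccccc1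
Why: Mitsunobu thioetherification: the acidic thiol displaces the activated primary C11–O bond by SN2, fast enough that ionisation to a cyclopropylcarbinyl cation should not compete.

Step 11
Reactants: 15 tetrazolyl sulfide
Product: 16 (8R)-8-[(1R,2R)-2-{[(1-phenyl-1H-tetrazol-5-yl)sulfonyl]methyl}cyclopropyl]oxocan-2-one
Conditions: (NH4)6Mo7O24·4H2O (cat.), 30% aq H2O2, EtOH, 0 °C → rt
Reagents that add atoms: hydrogen peroxide, OO
Why: Molybdate-catalysed peroxide oxidation of sulfide to sulfone; no alkene is present yet, and lactone and cyclopropane are inert.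

Step 12
Reactants: 17 (4S,5S)-2,2-dimethyl-1,3-dioxolane-4,5-dimethanol (2,3-O-isopropylidene-L-threitol)
Product: 18 [(4S,5S)-5-{[(tert-butyldimethylsilyl)oxy]methyl}-2,2-dimethyl-1,3-dioxolan-4-yl]methanol
Conditions: NaH (1.0 equiv), THF, 0 °C; TBSCl (1.0 equiv), rt
Reagents that add atoms: tert-butyl(chloro)dimethylsilane, CC(C)(C)[Si](C)(C)Cl
Why: Monosilylation through the monosodium alkoxide; the two CH2OH groups are homotopic (C2 axis), so that either one gives the same compound and both stereocentres of the L-tartaric acid series (later C13 and C14) are kept.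

Step 13
Reactants: 18 mono-TBS L-threitol acetonide
Product: 19 [(4S,5S)-5-{[(tert-butyldimethylsilyl)oxy]methyl}-2,2-dimethyl-1,3-dioxolan-4-yl]methyl trifluoromethanesulfonate
Conditions: Tf2O, 2,6-lutidine, CH2Cl2, −78 °C
Reagents that add atoms: trifluoromethanesulfonic anhydride, O=S(=O)(OS(=O)(=O)C(F)(F)F)C(F)(F)F
Why: Sulfonylation of the primary alcohol at low temperature gives a leaving group reactive enough for acetylide displacement next to a β-oxygen.

Step 14
Reactants: 19 primary triflate; 20 1-heptyne
Product: 21 tert-butyl{[(4S,5S)-2,2-dimethyl-5-(oct-2-ynyl)-1,3-dioxolan-4-yl]methoxy}dimethylsilane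
Conditions: 20, n-BuLi, THF, −78 °C; then 19, DMPU, −78 → 0 °C
Reagents that add atoms: none
Why: SN2 alkylation of a lithium acetylide by a primary triflate in the presence of DMPU forms C15–C16 without touching C14.

Step 15
Reactants: 21 oct-2-ynyl dioxolane
Product: 22 tert-butyl{[(4S,5S)-2,2-dimethyl-5-((Z)-oct-2-enyl)-1,3-dioxolan-4-yl]methoxy}dimethylsilane
Conditions: H2 (1 atm), Lindlar catalyst, quinoline, hexane/EtOAc, rt
Reagents that add atoms: none
Why: Lindlar semihydrogenation: syn delivery of H2 on poisoned palladium should stop at the Z-alkene C16=C17.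

Step 16
Reactants: 22 (Z)-oct-2-enyl dioxolane TBS ether
Product: 23 [(4S,5S)-2,2-dimethyl-5-((Z)-oct-2-enyl)-1,3-dioxolan-4-yl]methanol
Conditions: TBAF, THF, 0 °C → rt
Reagents that add atoms: none
Why: Fluoride desilylation, to which acetonide and alkene are inert.

Step 17
Reactants: 23 primary alcohol
Product: 24 (4R,5S)-2,2-dimethyl-5-((Z)-oct-2-enyl)-1,3-dioxolane-4-carbaldehyde
Conditions: Dess–Martin periodinane, CH2Cl2, 0 °C → rt
Reagents that add atoms: none
Why: Dess–Martin oxidation under near-neutral conditions gives the α-alkoxy aldehyde; the trans-dioxolane is the more stable epimer, so C13 should hold (the descriptor changes only through CIP priorities).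

Step 18
Reactants: 16 lactone sulfone; 24 acetonide aldehyde
Product: 25 (8R)-8-[(1R,2S)-2-{(E)-2-[(4S,5S)-2,2-dimethyl-5-((Z)-oct-2-enyl)-1,3-dioxolan-4-yl]ethenyl}cyclopropyl]oxocan-2-one
Conditions: 16, KHMDS (1.05 equiv), THF, −78 °C; then 24, −78 °C → rt
Reagents that add atoms: none
Why: Julia–Kocienski olefination: the potassium sulfonyl carbanion (C11–H is more acidic than the lactone α-H, and the trans-cyclopropane keeps C11 away from C1) adds to 24, and Smiles rearrangement followed by anti elimination of SO2 and tetrazolate should give the E-alkene C11=C12.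

Step 19
Reactants: 25 acetonide of the target
Product: 26 (8R)-8-[(1R,2S)-2-[(1E,3S,4S,6Z)-3,4-dihydroxydodeca-1,6-dienyl]cyclopropyl]oxocan-2-one (target)
Conditions: AcOH/THF/H2O (3:1:1), 40 °C
Reagents that add atoms: none
Why: Mild acid-catalysed acetal hydrolysis proceeds through the oxygen-stabilised 2-propyl cation and thus should release the diol before the allylic C13–O bond or the lactone reacts.

Compound list
1 | (R)-5-(hydroxymethyl)dihydrofuran-2(3H)-one | OC[C@H]1CCC(=O)O1 | starting material
2 | (triphenylphosphoranylidene)acetaldehyde | O=CC=P(c1ccccc1)(c1ccccc1)c1ccccc1 | starting material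
3 | (R)-5-oxotetrahydrofuran-2-carbaldehyde | O=C[C@H]1CCC(=O)O1 | intermediate
4 | (E)-3-[(2R)-5-oxotetrahydrofuran-2-yl]prop-2-enal | O=C/C=C/[C@H]1CCC(=O)O1 | intermediate
5 | (5R)-5-[(E)-3-hydroxyprop-1-enyl]dihydrofuran-2(3H)-one | OC/C=C/[C@H]1CCC(=O)O1 | intermediate
6 | (5R)-5-[(1R,2R)-2-(hydroxymethyl)cyclopropyl]dihydrofuran-2(3H)-one | OC[C@@H]1C[C@H]1[C@H]1CCC(=O)O1 | intermediate
7 | TBDPS ether of 6 | CC(C)(C)[Si](OC[C@@H]1C[C@H]1[C@H]1CCC(=O)O1)(c1ccccc1)c1ccccc1 | intermediate
8 | 1,3-diiodopropane | ICCCI | starting material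
9 | 3-(3-iodopropyl) derivative of 7 (C5 epimers) | CC(C)(C)[Si](OC[C@@H]1C[C@H]1[C@H]1CC(CCCI)C(=O)O1)(c1ccccc1)c1ccccc1 | intermediate
10 | 2-[(2R)-2-hydroxy-2-{(1R,2R)-2-[(tert-butyldiphenylsilyloxy)methyl]cyclopropyl}ethyl]cyclopentan-1-one (C5 epimers) | CC(C)(C)[Si](OC[C@@H]1C[C@H]1[C@H](O)CC1CCCC1=O)(c1ccccc1)c1ccccc1 | intermediate
11 | (2R)-2-[(1R,2R)-2-{[(tert-butyldiphenylsilyl)oxy]methyl}cyclopropyl]hexahydro-2H-cyclopenta[b]furan-6a-ol (cis-fused lactol, closed tautomer of 10) | CC(C)(C)[Si](OC[C@@H]1C[C@H]1[C@H]1CC2CCCC2(O)O1)(c1ccccc1)c1ccccc1 | intermediate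
12 | (8R)-6-iodo-8-[(1R,2R)-2-{[(tert-butyldiphenylsilyl)oxy]methyl}cyclopropyl]oxocan-2-one | CC(C)(C)[Si](OC[C@@H]1C[C@H]1[C@H]1CC(I)CCCC(=O)O1)(c1ccccc1)c1ccccc1 | intermediate
13 | (8R)-8-[(1R,2R)-2-{[(tert-butyldiphenylsilyl)oxy]methyl}cyclopropyl]oxocan-2-one | CC(C)(C)[Si](OC[C@@H]1C[C@H]1[C@H]1CCCCCC(=O)O1)(c1ccccc1)c1ccccc1 | intermediate
14 | (8R)-8-[(1R,2R)-2-(hydroxymethyl)cyclopropyl]oxocan-2-one | OC[C@@H]1C[C@H]1[C@H]1CCCCCC(=O)O1 | intermediate
15 | (8R)-8-[(1R,2R)-2-{[(1-phenyl-1H-tetrazol-5-yl)sulfanyl]methyl}cyclopropyl]oxocan-2-one | c1ccccc1-n1nnnc1SC[C@@H]1C[C@H]1[C@H]1CCCCCC(=O)O1 | intermediate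
16 | (8R)-8-[(1R,2R)-2-{[(1-phenyl-1H-tetrazol-5-yl)sulfonyl]methyl}cyclopropyl]oxocan-2-one | c1ccccc1-n1nnnc1S(=O)(=O)C[C@@H]1C[C@H]1[C@H]1CCCCCC(=O)O1 | intermediate
17 | (4S,5S)-2,2-dimethyl-1,3-dioxolane-4,5-dimethanol | OC[C@@H]1OC(C)(C)O[C@H]1CO | starting material
18 | mono-TBS ether of 17 | OC[C@@H]1OC(C)(C)O[C@H]1CO[Si](C)(C)C(C)(C)C | intermediate
19 | triflate of 18 | O=S(=O)(OC[C@@H]1OC(C)(C)O[C@H]1CO[Si](C)(C)C(C)(C)C)C(F)(F)F | intermediate
20 | 1-heptyne | C#CCCCCC | starting material
21 | tert-butyl{[(4S,5S)-2,2-dimethyl-5-(oct-2-ynyl)-1,3-dioxolan-4-yl]methoxy}dimethylsilane | CCCCCC#CC[C@@H]1OC(C)(C)O[C@H]1CO[Si](C)(C)C(C)(C)C | intermediate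
22 | tert-butyl{[(4S,5S)-2,2-dimethyl-5-((Z)-oct-2-enyl)-1,3-dioxolan-4-yl]methoxy}dimethylsilane | CCCCC/C=C\C[C@@H]1OC(C)(C)O[C@H]1CO[Si](C)(C)C(C)(C)C | intermediate
23 | [(4S,5S)-2,2-dimethyl-5-((Z)-oct-2-enyl)-1,3-dioxolan-4-yl]methanol | CCCCC/C=C\C[C@@H]1OC(C)(C)O[C@H]1CO | intermediate
24 | (4R,5S)-2,2-dimethyl-5-((Z)-oct-2-enyl)-1,3-dioxolane-4-carbaldehyde | CCCCC/C=C\C[C@@H]1OC(C)(C)O[C@H]1C=O | intermediate
25 | acetonide of the target | CCCCC/C=C\C[C@@H]1OC(C)(C)O[C@H]1/C=C/[C@@H]1C[C@H]1[C@H]1CCCCCC(=O)O1 | intermediate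
26 | (8R)-8-[(1R,2S)-2-[(1E,3S,4S,6Z)-3,4-dihydroxydodeca-1,6-dienyl]cyclopropyl]oxocan-2-one | CCCCC/C=C\C[C@H](O)[C@@H](O)/C=C/[C@@H]1C[C@H]1[C@H]1CCCCCC(=O)O1 | target

Total step count: 19. Longest linear sequence: 13 steps (steps 1–11, 18, 19).

Steps most likely to fail

Step 7. A cyclopentanone favours the open tautomer 10, so the hypoiodite may form at the free C7 hydroxyl instead of the lactol hydroxyl. That would lead to hydrogen abstraction or oxidation at C7, and scission of the peripheral C1–C2 bond may also compete.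
Fallback, from 10: acid-catalysed perketalisation with H2O2 (cat. TsOH, Et2O) should lock the closed form as the bicyclic α-alkoxy hydroperoxide F1. Single-electron cleavage of its O–O bond with FeSO4·7H2O in MeOH in the presence of benzenethiol gives the same C1 alkoxy radical from the closed form only. β-Scission of C1–C5 and hydrogen transfer from the thiol to C5 follow. The route is rejoined at 13, and 12 is bypassed.

Step 6. The C2 radical may abstract hydrogen from THF before the second electron transfer, which is simple loss of iodine. The basic organosamarium may also enolise the lactone instead of adding to it.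
Fallback, from 9: displacement of iodide with sodium benzenesulfinate (DMF) gives the phenyl sulfone F2. Its sulfonyl carbanion (LiHMDS, 2.2 equiv, THF, −78 °C → rt) acylates intramolecularly at C1 in a Dieckmann-type closure, driven by deprotonation of the product, and gives the β-keto sulfone F3. Reductive desulfonylation with aluminium amalgam (THF/H2O) removes the activating group, and the route is rejoined at 10.

Step 19. Acid may ionise the allylic C13–O bond, since the cation is stabilised by the alkene and the cyclopropane. Allylic transposition or cyclopropane opening would follow, and the strained lactone may hydrolyse.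
Fallback, from 22: aqueous trifluoroacetic acid strips acetonide and TBS before the sensitive vinylcyclopropane exists and gives (2S,3S,5Z)-undec-5-ene-1,2,3-triol F4. TESCl/imidazole gives the tris-TES ether F5. Swern conditions oxidise the primary TES ether selectively to the bis-TES aldehyde F6. Julia–Kocienski coupling with 16 gives the bis-TES ether of the target F7, and buffered HF·pyridine releases the diol without protic acid. The route is rejoined at 26.

Further compounds
F1 | step 7 | (2R)-6a-hydroperoxy-2-[(1R,2R)-2-{[(tert-butyldiphenylsilyl)oxy]methyl}cyclopropyl]hexahydro-2H-cyclopenta[b]furan | CC(C)(C)[Si](OC[C@@H]1C[C@H]1[C@H]1CC2CCCC2(OO)O1)(c1ccccc1)c1ccccc1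
F2 | step 6 | 3-[3-(phenylsulfonyl)propyl] analogue of 9 | CC(C)(C)[Si](OC[C@@H]1C[C@H]1[C@H]1CC(CCCS(=O)(=O)c2ccccc2)C(=O)O1)(c1ccccc1)c1ccccc1
F3 | step 6 | 5-(phenylsulfonyl) derivative of hydroxy ketone 10 (sulfone on C2) | CC(C)(C)[Si](OC[C@@H]1C[C@H]1[C@H](O)CC1CCC(C1=O)S(=O)(=O)c1ccccc1)(c1ccccc1)c1ccccc1
F4 | step 19 | (2S,3S,5Z)-undec-5-ene-1,2,3-triol | CCCCC/C=C\C[C@H](O)[C@@H](O)CO
F5 | step 19 | tris(triethylsilyl) ether of F4 | CCCCC/C=C\C[C@H](O[Si](CC)(CC)CC)[C@@H](O[Si](CC)(CC)CC)CO[Si](CC)(CC)CC
F6 | step 19 | (2R,3S,5Z)-2,3-bis(triethylsilyloxy)undec-5-enal | CCCCC/C=C\C[C@H](O[Si](CC)(CC)CC)[C@@H](O[Si](CC)(CC)CC)C=O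
F7 | step 19 | 13,14-bis(triethylsilyl) ether of the target | CCCCC/C=C\C[C@H](O[Si](CC)(CC)CC)[C@@H](O[Si](CC)(CC)CC)/C=C/[C@@H]1C[C@H]1[C@H]1CCCCCC(=O)O1
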